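Ring C, stripped of bromine, is a 5-aryloxyresorcinol: its C1, C3 and C5 oxygens and six carbons are those of a triketide. The route therefore disconnects the ring C C3–C4 bond and traces ring C to a 4-aryloxy-6-methyl-2-pyrone, whose C4 oxygen already carries the ring A–ring B diaryl ether (all five hydroxyls as methyl ethers). In one operation methoxide opens the lactone and the freed methyl ketone enolate closes onto the new ester, so the pyrone's C2–C6 plus methyl carbon become the arene and its carbonyl and ring oxygens become the two ring C hydroxyls. The precursor comes from triacetic acid lactone; bromine follows at C4 by directed lithiation.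

Key step: step 6

Remarks on the chemistry
- Ring lettering: ring A is the terminal 2,4,6-trioxygenated ring, ring B the central ring, ring C the brominated ring. Ring C is numbered from the carbon bearing the ether oxygen (C1), so its hydroxyls sit on C3 and C5 and bromine on C4.
- Assumption: 4-bromo-2,6-dimethoxybenzaldehyde is taken as a purchasable building block.
- The electron-rich phenols (3, 7, 12, 16, 17) are handled under argon.
- The pyrone is activated as its 4-bromide, not as a sulfonate, so that the hindered phenoxide has only carbon to attack.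
- Bromine is placed on ring C by lithiation between two MOM ethers, because any Br+ source would also attack the methoxylated rings A and B.

Step 1
Reactants: 1 2,4,6-trimethoxybenzaldehyde
Product: 3 2,4,6-trimethoxyphenol, via 2,4,6-trimethoxyphenyl formate 2 (not isolated)
Conditions: mCPBA, CH2Cl2, 0 °C to rt; NaHCO3 wash; then K2CO3 (cat.), MeOH, rt
Reagents that add atoms: 3-chloroperoxybenzoic acid (mCPBA), OOC(=O)c1cccc(Cl)c1
Why: Dakin-type Baeyer–Villiger oxidation, in which the electron-rich trimethoxyphenyl group migrates in preference to hydride in the Criegee intermediate and the formate 2 is then cleaved by base-catalysed methanolysis.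

Step 2
Reactants: 3 2,4,6-trimethoxyphenol; 4 4-bromo-2,6-dimethoxybenzaldehyde
Product: 5 2,6-dimethoxy-4-(2,4,6-trimethoxyphenoxy)benzaldehyde
Conditions: CuI (10 mol%), picolinic acid (20 mol%), K3PO4, DMSO, 90 °C
Reagents that add atoms: none
Why: Ullmann-type diaryl ether synthesis, for which CuI/picolinic acid accepts doubly ortho-substituted phenols and the bromide para to the formyl group is an activated partner.

Step 3
Reactants: 5 2,6-dimethoxy-4-(2,4,6-trimethoxyphenoxy)benzaldehyde
Product: 7 2,6-dimethoxy-4-(2,4,6-trimethoxyphenoxy)phenol, via aryl formate 6 (not isolated)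
Conditions: mCPBA, CH2Cl2, 0 °C to rt; NaHCO3 wash; then K2CO3 (cat.), MeOH, rt
Reagents that add atoms: 3-chloroperoxybenzoic acid (mCPBA), OOC(=O)c1cccc(Cl)c1
Why: Dakin-type Baeyer–Villiger oxidation again, the 2,6-dimethoxy-4-aryloxyphenyl group migrating readily and peracid addition to the aldehyde being faster than oxidation of the methoxylated rings.

Step 4
Reactants: 8 triacetic acid lactone (4-hydroxy-6-methyl-2H-pyran-2-one)
Product: 9 4-bromo-6-methyl-2H-pyran-2-one
Conditions: Bu4NBr, P2O5, toluene, 100 °C
Reagents that add atoms: tetrabutylammonium bromide, CCCC[N+](CCCC)(CCCC)CCCC.[Br-]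
Why: Dehydrative bromination of a vinylogous acid, in which P2O5 turns the 4-hydroxyl into a phosphate leaving group that bromide displaces by addition–elimination at C4.

Step 5
Reactants: 7 2,6-dimethoxy-4-(2,4,6-trimethoxyphenoxy)phenol; 9 4-bromo-6-methyl-2H-pyran-2-one
Product: 10 4-[2,6-dimethoxy-4-(2,4,6-trimethoxyphenoxy)phenoxy]-6-methyl-2H-pyran-2-one
Conditions: K2CO3, DMF, 50 °C
Reagents that add atoms: none
Why: Addition–elimination (vinylogous acyl substitution) of the phenoxide of 7 at C4 of the 4-bromo-2-pyrone, a vinylogous acid bromide, which is far easier than arylating a hindered oxygen.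

Step 6
Reactants: 10 4-[2,6-dimethoxy-4-(2,4,6-trimethoxyphenoxy)phenoxy]-6-methyl-2H-pyran-2-one
Product: 12 5-[2,6-dimethoxy-4-(2,4,6-trimethoxyphenoxy)phenoxy]benzene-1,3-diol, via open-chain keto ester 11 (not isolated)
Conditions: NaOMe (5 equiv), dry MeOH, reflux; then 1 M HCl
Reagents that add atoms: none
Why: Methoxide adds to the lactone carbonyl (pyrone C2), the C2–O1 bond breaks and the E-enoate 11 forms with its ester and its CH2C(O)CH3 arm held cis on the old C3=C4 double bond; the methyl ketone enolate (old C6 methyl) then attacks the ester carbon, methoxide is expelled and the resulting 5-aryloxycyclohex-4-ene-1,3-dione tautomerises to the resorcinolate, which makes the sequence irreversible. The closest known reaction type is the alkoxide-induced opening and Claisen (Dieckmann-type) reclosure of 4-alkoxy-6-methyl-2-pyrones to phloroglucinol monoethers. Ring C closes in a 6-(enolendo)-exo-trig mode, the new bond joining ring C C3 (old lactone carbonyl) to C4 (old methyl carbon); no stereocentre arises. An aldol closure is not open to 11 because its central carbonyl is masked as the aryl enol ether, so the Claisen mode is the only six-membered option. The selectivity needed is acyl attack at C2 and not conjugate attack at C4, which would expel the ring B aryloxide; the two methoxy groups flanking the ring B oxygen screen C4, and in NaOMe/MeOH the opened ester should rest as its γ-deprotonated dienolate, which resists conjugate exchange.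

Step 7
Reactants: 12 5-[2,6-dimethoxy-4-(2,4,6-trimethoxyphenoxy)phenoxy]benzene-1,3-diol
Product: 13 1,3-bis(methoxymethoxy)-5-[2,6-dimethoxy-4-(2,4,6-trimethoxyphenoxy)phenoxy]benzene
Conditions: NaH (2.5 equiv), MOMCl (2.5 equiv), DMF, 0 °C to rt
Reagents that add atoms: chloromethyl methyl ether (MOMCl), COCCl
Why: Williamson-type O-alkylation of the resorcinol dianion with a hard electrophile, which installs on ring C the two strongest ortho-directing ether groups in the molecule.

Step 8
Reactants: 13 1,3-bis(methoxymethoxy)-5-[2,6-dimethoxy-4-(2,4,6-trimethoxyphenoxy)phenoxy]benzene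
Product: 15 2-bromo-5-[2,6-dimethoxy-4-(2,4,6-trimethoxyphenoxy)phenoxy]-1,3-bis(methoxymethoxy)benzene, via ring C aryllithium 14 (not isolated)
Conditions: n-BuLi (1.1 equiv), THF, −20 °C, 1 h; then BrCCl2CCl2Br, −78 °C to rt
Reagents that add atoms: 1,2-dibromo-1,1,2,2-tetrachloroethane, BrC(Cl)(Cl)C(Cl)(Cl)Br
Why: Directed ortho-metalation, in which ring C C4–H lies between two chelating MOM ethers and should be lithiated ahead of the C–H bonds flanked by methyl or aryl ethers, after which aryllithium 14 takes bromine from the haloalkane, so no electrophilic bromine meets rings A and B.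

Step 9
Reactants: 15 2-bromo-5-[2,6-dimethoxy-4-(2,4,6-trimethoxyphenoxy)phenoxy]-1,3-bis(methoxymethoxy)benzene
Product: 16 2-bromo-5-[2,6-dimethoxy-4-(2,4,6-trimethoxyphenoxy)phenoxy]benzene-1,3-diol
Conditions: HCl (cat., 1.25 M in MeOH), MeOH, rt to 40 °C
Reagents that add atoms: none
Why: Acid-catalysed acetal exchange (MOM cleavage) in methanol, done as a separate step so that the formaldehyde equivalent leaves as dimethoxymethane before the phloroglucinol-type rings A and B are unmasked.

Step 10
Reactants: 16 2-bromo-5-[2,6-dimethoxy-4-(2,4,6-trimethoxyphenoxy)phenoxy]benzene-1,3-diol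
Product: 17 2-[4-(4-bromo-3,5-dihydroxyphenoxy)-3,5-dihydroxyphenoxy]benzene-1,3,5-triol (target)
Conditions: BBr3 (10 equiv), CH2Cl2, −78 °C to rt; then H2O, 0 °C
Reagents that add atoms: none
Why: Lewis-acid ether cleavage, in which bromide attacks the methyl carbon of each BBr3-complexed aryl methyl ether while the aryl bromide and the two diaryl ether bonds, having only sp2 C–O bonds, should stay intact.

Compound list
1 | 2,4,6-trimethoxybenzaldehyde | COc1cc(OC)c(C=O)c(OC)c1 | starting material
2 | 2,4,6-trimethoxyphenyl formate | COc1cc(OC)c(OC=O)c(OC)c1 | intermediate (not isolated)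
3 | 2,4,6-trimethoxyphenol | COc1cc(OC)c(O)c(OC)c1 | intermediate
4 | 4-bromo-2,6-dimethoxybenzaldehyde | COc1cc(Br)cc(OC)c1C=O | starting material
5 | 2,6-dimethoxy-4-(2,4,6-trimethoxyphenoxy)benzaldehyde | COc1cc(OC)c(Oc2cc(OC)c(C=O)c(OC)c2)c(OC)c1 | intermediate
6 | 2,6-dimethoxy-4-(2,4,6-trimethoxyphenoxy)phenyl formate | COc1cc(OC)c(Oc2cc(OC)c(OC=O)c(OC)c2)c(OC)c1 | intermediate (not isolated)
7 | 2,6-dimethoxy-4-(2,4,6-trimethoxyphenoxy)phenol | COc1cc(OC)c(Oc2cc(OC)c(O)c(OC)c2)c(OC)c1 | intermediate
8 | triacetic acid lactone (4-hydroxy-6-methyl-2H-pyran-2-one) | Cc1cc(O)cc(=O)o1 | starting material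
9 | 4-bromo-6-methyl-2H-pyran-2-one | Cc1cc(Br)cc(=O)o1 | intermediate
10 | 4-[2,6-dimethoxy-4-(2,4,6-trimethoxyphenoxy)phenoxy]-6-methyl-2H-pyran-2-one | Cc1cc(Oc2c(OC)cc(Oc3c(OC)cc(OC)cc3OC)cc2OC)cc(=O)o1 | intermediate (key-step precursor)
11 | methyl (2E)-3-[2,6-dimethoxy-4-(2,4,6-trimethoxyphenoxy)phenoxy]-5-oxohex-2-enoate | COC(=O)/C=C(/Oc1c(OC)cc(Oc2c(OC)cc(OC)cc2OC)cc1OC)CC(C)=O | intermediate (not isolated)
12 | 5-[2,6-dimethoxy-4-(2,4,6-trimethoxyphenoxy)phenoxy]benzene-1,3-diol | Oc1cc(O)cc(Oc2c(OC)cc(Oc3c(OC)cc(OC)cc3OC)cc2OC)c1 | intermediate (key-step product)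
13 | 1,3-bis(methoxymethoxy)-5-[2,6-dimethoxy-4-(2,4,6-trimethoxyphenoxy)phenoxy]benzene | COCOc1cc(OCOC)cc(Oc2c(OC)cc(Oc3c(OC)cc(OC)cc3OC)cc2OC)c1 | intermediate
14 | {4-[2,6-dimethoxy-4-(2,4,6-trimethoxyphenoxy)phenoxy]-2,6-bis(methoxymethoxy)phenyl}lithium | [Li]c1c(OCOC)cc(Oc2c(OC)cc(Oc3c(OC)cc(OC)cc3OC)cc2OC)cc1OCOC | intermediate (not isolated)
15 | 2-bromo-5-[2,6-dimethoxy-4-(2,4,6-trimethoxyphenoxy)phenoxy]-1,3-bis(methoxymethoxy)benzene | COCOc1cc(Oc2c(OC)cc(Oc3c(OC)cc(OC)cc3OC)cc2OC)cc(OCOC)c1Br | intermediate
16 | 2-bromo-5-[2,6-dimethoxy-4-(2,4,6-trimethoxyphenoxy)phenoxy]benzene-1,3-diol | Oc1cc(Oc2c(OC)cc(Oc3c(OC)cc(OC)cc3OC)cc2OC)cc(O)c1Br | intermediate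
17 | 2-[4-(4-bromo-3,5-dihydroxyphenoxy)-3,5-dihydroxyphenoxy]benzene-1,3,5-triol | Oc1cc(O)c(Oc2cc(O)c(Oc3cc(O)c(Br)c(O)c3)c(O)c2)c(O)c1 | target

Total step count: 10
Longest linear sequence: 9 steps (steps 1, 2, 3, 5, 6, 7, 8, 9, 10; step 4 is a one-step side branch)

Steps most likely to fail

1. Step 6. What may go wrong: methoxide adds to pyrone C4, or to the β-carbon of the opened enoate 11, faster than it acylates. The ring B aryloxide is then expelled, returning phenol 7 together with 5-methoxyresorcinol. Fallback: ring C is brought in ready-made and the ring B–O–ring C bond is formed by arylation. Commercial 5-bromobenzene-1,3-diol is converted with NaH and MOMCl in DMF into 1-bromo-3,5-bis(methoxymethoxy)benzene F1. Phenol 7 is then coupled with it under CuI/picolinic acid/K3PO4 in DMSO at 100 °C (Ullmann-type ether synthesis). This fallback sets out from 7 and comes back to the route at 13, by-passing 9, 10 and 12.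

2. Step 8. What may go wrong: lithiation is not confined to ring C C4 but spreads to the methoxy-flanked C–H bonds of ring A or the aryloxy-flanked ones of rings B and C, so that regioisomeric bromides form. Fallback: the unprotected diol 12 is brominated at all three ring C positions, each of which is ortho to a hydroxyl. The reagent is the N-bromoamine made from Br2 (3 equiv) and t-BuNH2 in toluene at −70 °C, a phenol-directed ortho-brominating agent that is expected to leave aryl methyl ethers alone. This should give 2,4,6-tribromo-5-[2,6-dimethoxy-4-(2,4,6-trimethoxyphenoxy)phenoxy]benzene-1,3-diol F2. Na2SO3/NaOH in aqueous MeOH at rt should then remove reductively the two bromines that stand para to a hydroxyl and keep the one between the hydroxyls; the same selectivity converts 2,4,6-tribromoresorcinol into 2-bromoresorcinol. This fallback sets out from 12 and comes back at 16, replacing steps 7 to 9.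

3. Step 2. What may go wrong: the doubly ortho-substituted, easily oxidised phenoxide couples slowly while the formyl group is consumed by base at 90 °C. Fallback: an aldehyde-free partner that already carries the ring B oxygen is used. Commercial 4-bromo-2,6-dimethoxyphenol is benzylated (BnBr, K2CO3, DMF) to 2-(benzyloxy)-5-bromo-1,3-dimethoxybenzene F3. This is coupled with 3 (CuI, N,N-dimethylglycine, Cs2CO3, dioxane, 100 °C) to 2-(benzyloxy)-1,3-dimethoxy-5-(2,4,6-trimethoxyphenoxy)benzene F4, which is hydrogenolysed (H2, Pd/C, EtOAc) to phenol 7. This fallback sets out from 3 and comes back at 7, replacing steps 2 and 3.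

Further compounds
F1 | step 6 | 1-bromo-3,5-bis(methoxymethoxy)benzene | COCOc1cc(Br)cc(OCOC)c1
F2 | step 8 | 2,4,6-tribromo-5-[2,6-dimethoxy-4-(2,4,6-trimethoxyphenoxy)phenoxy]benzene-1,3-diol | Oc1c(Br)c(O)c(Br)c(Oc2c(OC)cc(Oc3c(OC)cc(OC)cc3OC)cc2OC)c1Br
F3 | step 2 | 2-(benzyloxy)-5-bromo-1,3-dimethoxybenzene | COc1cc(Br)cc(OC)c1OCc1ccccc1
F4 | step 2 | 2-(benzyloxy)-1,3-dimethoxy-5-(2,4,6-trimethoxyphenoxy)benzene | COc1cc(OC)c(Oc2cc(OC)c(OCc3ccccc3)c(OC)c2)c(OC)c1
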